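The route rests on disconnecting, in the 2,2-dimethyl-4-methylenecyclohexanol ring, the bond between carbinol carbon C-1 and the adjacent ring CH2 (C-6). If the exocyclic methylene at C-4 is read as a latent ketone, C-1 and C-4 are 1,4-dioxygenated, a dissonant pattern, so the bond must join two electrophilic carbons. SmI2 does this by polarity reversal: a neopentyl aldehyde (C-1) is coupled reductively with the β-carbon (C-6) of a vinyl ketone (C-4), closing the ring and setting the carbinol centre at once. The precursor is an acyclic (R)-γ-keto aldehyde whose one stereocentre comes from an organocatalytic Michael addition of isobutyraldehyde to a geraniol-derived nitroalkene.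

Key step: step 8

Remark: ring locants are C-1 (CHOH), C-2 (CMe2), C-3 (side chain), C-4 (C=CH2), C-5, C-6; TBDPS = tert-butyldiphenylsilyl; geraniol, isofraxidin and all reagents are taken as commercial; the amine–thiourea catalyst is assumed to follow its usual sense of induction, and the antipode that gives (R)-11 is used.

Step 1
Reactants: 1 geraniol; 2 tert-butyl(chloro)diphenylsilane (TBDPSCl)
Product: 3 tert-butyl{[(2E)-3,7-dimethylocta-2,6-dien-1-yl]oxy}diphenylsilane
Conditions: TBDPSCl (1.1 equiv), imidazole (2 equiv), DMF, 0 °C → rt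
Reagents that add atoms: TBDPSCl, CC(C)(C)[Si](Cl)(c1ccccc1)c1ccccc1
Why: Silyl ether formation masks the allylic hydroxyl with a group that should survive the Grignard, oxidation, SmI2 and ylide steps and is removed by fluoride.

Step 2
Reactants: 3 geranyl TBDPS ether
Product: 5 (4E)-6-[(TBDPS)oxy]-4-methylhex-4-enal, via 6,7-epoxide 4 (not isolated)
Conditions: mCPBA (1.05 equiv), CH2Cl2, −20 → 0 °C; then H5IO6 (1.2 equiv), THF–H2O, 0 °C
Reagents that add atoms: mCPBA (3-chloroperbenzoic acid), OOC(=O)c1cccc(Cl)c1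
Why: Prilezhaev epoxidation should prefer the distal trisubstituted alkene (the proximal one is deactivated by the allylic silyloxy group), and periodic acid cleavage of the epoxide (Malaprade-type) gives the aldehyde with the E-alkene of the side chain inherited from geraniol.

Step 3
Reactants: 5 aldehyde; 6 nitromethane
Product: 9 tert-butyl{[(2E,6E)-3-methyl-7-nitrohepta-2,6-dien-1-yl]oxy}diphenylsilane, via nitro alcohol 7 (not isolated), via nitro mesylate 8 (not isolated)
Conditions: MeNO2 (10 equiv), KOtBu (10 mol%), THF–tBuOH, 0 °C; concentrate; MsCl, Et3N, CH2Cl2, −20 → 0 °C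
Reagents that add atoms: nitromethane, C[N+](=O)[O-]
Why: Henry reaction followed by mesylation and E1cB elimination should give the conjugated (E)-nitroalkene, which serves as an α-acyl cation equivalent for the branching carbon.

Step 4
Reactants: 9 nitroalkene; 10 isobutyraldehyde
Product: 12 (3R,6E)-8-[(TBDPS)oxy]-2,2,6-trimethyl-3-(nitromethyl)oct-6-en-1-ol, via nitro aldehyde 11 (not isolated)
Conditions: isobutyraldehyde (5 equiv), 1-(2-aminocyclohexyl)-3-[3,5-bis(trifluoromethyl)phenyl]thiourea (trans, single enantiomer, 15 mol%), PhCO2H (15 mol%), toluene, rt; evaporate volatiles; NaBH4, MeOH, 0 °C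
Reagents that add atoms: isobutyraldehyde, CC(C)C=O
Why: Bifunctional primary amine–thiourea catalysis (enamine Michael addition) should form the quaternary carbon and set the single stereocentre (R) by attack of the isobutyraldehyde enamine on one face of the thiourea-bound nitroalkene, and in situ reduction masks the neopentyl aldehyde.

Step 5
Reactants: 12 nitro alcohol
Product: 15 (3R)-3-{(3E)-5-[(TBDPS)oxy]-3-methylpent-3-en-1-yl}-4,4-dimethyloxolan-2-ol (anomer mixture), via sodium nitronate 13 (not isolated), via hydroxy aldehyde 14 (not isolated)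
Conditions: NaOMe, MeOH, 0 °C; then aq TiCl3 (4.5 equiv), NH4OAc buffer (pH 5–6), THF–H2O, 0 °C → rt
Reagents that add atoms: water, O
Why: Reductive Nef reaction: trivalent titanium reduces the nitronate to the imine, which hydrolyses to the aldehyde and is trapped by the γ-hydroxyl as the lactol, sheltering the α-stereocentre from enolization.

Step 6
Reactants: 15 lactol; 16 vinylmagnesium bromide
Product: 18 (3R,4RS)-3-{(3E)-5-[(TBDPS)oxy]-3-methylpent-3-en-1-yl}-2,2-dimethylhex-5-ene-1,4-diol, via magnesium alkoxide aldehyde 17 (not isolated)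
Conditions: CH2=CHMgBr (4 equiv), THF, −78 → 0 °C; aq NH4Cl
Reagents that add atoms: vinylmagnesium bromide, C=C[Mg]Br
Why: The first equivalent of the Grignard reagent deprotonates the lactol, whose magnesium lactolate opens to the alkoxide aldehyde, and Grignard addition to this aldehyde installs the two carbons that become C-5 and C-6, the configuration of the new carbinol being irrelevant because it is oxidized next.

Step 7
Reactants: 18 diol
Product: 19 (3R)-3-{(3E)-5-[(TBDPS)oxy]-3-methylpent-3-en-1-yl}-2,2-dimethyl-4-oxohex-5-enal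
Conditions: (COCl)2, DMSO, CH2Cl2, −78 °C; iPr2NEt, −78 → −30 °C; pH 7 buffer; used at once
Reagents that add atoms: none
Why: Swern oxidation activates both hydroxyls before any carbonyl is formed, which avoids lactol-to-lactone over-oxidation of the 1,4-diol, while low temperature and the hindered base should spare the stereocentre α to the new vinyl ketone.

Step 8
Reactants: 19 keto aldehyde
Product: 20 (2R,4R)-2-{(3E)-5-[(TBDPS)oxy]-3-methylpent-3-en-1-yl}-4-hydroxy-3,3-dimethylcyclohexan-1-one
Conditions: SmI2 (2.5 equiv, 0.1 M in THF), tBuOH (3 equiv), THF (0.01 M), −78 → −20 °C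
Reagents that add atoms: none
Why: Electron transfer from divalent samarium gives a samarium-bound ketyl at the aldehyde carbon (or the β-radical of the reduced enone), which bonds to the terminal β-carbon of the vinyl ketone; a second electron transfer gives the samarium enolate, protonated by tBuOH to the ketone. The closest known reaction type is the SmI2 ketyl–olefin reductive coupling of aldehydes with vinyl ketones and acrylates to γ-hydroxy carbonyl compounds, including its endo-mode intramolecular variants. The six-membered ring closes in 6-endo-trig mode, which is enforced electronically because only attack at the unsubstituted β-carbon gives the stabilized α-keto radical, whereas 5-exo attack at the α-carbon would give a primary radical. The new carbinol centre is controlled by the existing stereocentre: in a chair-like transition state the side chain is equatorial and the bulky samarium alkoxide is pseudo-equatorial and anti to the enone, so hydroxyl and side chain should emerge cis. The step needs chemoselectivity over enone hydrodimerization, plain conjugate reduction and reductive aldol closure to a cyclopentanol; high dilution, low temperature, a weak proton donor and the gem-dimethyl group next to the aldehyde favour the intramolecular coupling.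

Step 9
Reactants: 20 hydroxy ketone; 21 methyltriphenylphosphonium bromide
Product: 22 (1R,3S)-3-{(3E)-5-[(TBDPS)oxy]-3-methylpent-3-en-1-yl}-2,2-dimethyl-4-methylidenecyclohexan-1-ol
Conditions: Ph3PCH3Br (4 equiv), KOtBu (3.8 equiv), THF, 0 → 50 °C
Reagents that add atoms: methyltriphenylphosphonium bromide, C[P+](c1ccccc1)(c1ccccc1)c1ccccc1.[Br-]
Why: Wittig methylenation with excess ylide tolerates the hydroxyl as its alkoxide, and the centre α to the ketone already holds the thermodynamically preferred equatorial orientation, so brief base exposure should not change it.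

Step 10
Reactants: 22 silyl ether
Product: 23 (1R,3S)-3-[(3E)-5-hydroxy-3-methylpent-3-en-1-yl]-2,2-dimethyl-4-methylidenecyclohexan-1-ol
Conditions: Bu4NF (1.5 equiv), THF, 0 °C → rt
Reagents that add atoms: none
Why: Fluoride-mediated desilylation frees the primary allylic alcohol without touching the alkenes or the secondary alcohol.

Step 11
Reactants: 23 diol; 24 isofraxidin (7-hydroxy-6,8-dimethoxy-2H-chromen-2-one)
Product: 25 7-{[(2E)-5-[(1S,3R)-3-hydroxy-2,2-dimethyl-6-methylidenecyclohexyl]-3-methylpent-2-en-1-yl]oxy}-6,8-dimethoxy-2H-chromen-2-one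
Conditions: isofraxidin (1.1 equiv), PPh3 (1.3 equiv), DIAD (1.3 equiv), THF, 0 °C → rt
Reagents that add atoms: isofraxidin, COc1cc2ccc(=O)oc2c(OC)c1O
Why: Mitsunobu etherification should activate only the unhindered primary allylic hydroxyl (the secondary hydroxyl next to the quaternary carbon is too hindered), and the acidic phenol displaces it with retention of the E-alkene.

Compound list
1 | geraniol, (2E)-3,7-dimethylocta-2,6-dien-1-ol | CC(C)=CCC/C(C)=C/CO | starting material
2 | tert-butyl(chloro)diphenylsilane | CC(C)(C)[Si](Cl)(c1ccccc1)c1ccccc1 | starting material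
3 | tert-butyl{[(2E)-3,7-dimethylocta-2,6-dien-1-yl]oxy}diphenylsilane | CC(C)=CCC/C(C)=C/CO[Si](c1ccccc1)(c1ccccc1)C(C)(C)C | intermediate
4 | tert-butyl{[(2E)-5-(3,3-dimethyloxiran-2-yl)-3-methylpent-2-en-1-yl]oxy}diphenylsilane (racemic epoxide) | CC1(C)OC1CC/C(C)=C/CO[Si](c1ccccc1)(c1ccccc1)C(C)(C)C | intermediate
5 | (4E)-6-[(TBDPS)oxy]-4-methylhex-4-enal | O=CCC/C(C)=C/CO[Si](c1ccccc1)(c1ccccc1)C(C)(C)C | intermediate
6 | nitromethane | C[N+](=O)[O-] | starting material
7 | (5E)-7-[(TBDPS)oxy]-5-methyl-1-nitrohept-5-en-2-ol (racemic) | OC(C[N+](=O)[O-])CC/C(C)=C/CO[Si](c1ccccc1)(c1ccccc1)C(C)(C)C | intermediate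
8 | methanesulfonate of 7 | CS(=O)(=O)OC(C[N+](=O)[O-])CC/C(C)=C/CO[Si](c1ccccc1)(c1ccccc1)C(C)(C)C | intermediate
9 | tert-butyl{[(2E,6E)-3-methyl-7-nitrohepta-2,6-dien-1-yl]oxy}diphenylsilane | [O-][N+](=O)/C=C/CC/C(C)=C/CO[Si](c1ccccc1)(c1ccccc1)C(C)(C)C | intermediate
10 | isobutyraldehyde (2-methylpropanal) | CC(C)C=O | starting material
11 | (3R,6E)-8-[(TBDPS)oxy]-2,2,6-trimethyl-3-(nitromethyl)oct-6-enal | O=CC(C)(C)[C@H](C[N+](=O)[O-])CC/C(C)=C/CO[Si](c1ccccc1)(c1ccccc1)C(C)(C)C | intermediate
12 | (3R,6E)-8-[(TBDPS)oxy]-2,2,6-trimethyl-3-(nitromethyl)oct-6-en-1-ol | OCC(C)(C)[C@H](C[N+](=O)[O-])CC/C(C)=C/CO[Si](c1ccccc1)(c1ccccc1)C(C)(C)C | intermediate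
13 | sodium nitronate of 12 | OCC(C)(C)[C@H](C=[N+]([O-])[O-])CC/C(C)=C/CO[Si](c1ccccc1)(c1ccccc1)C(C)(C)C.[Na+] | intermediate
14 | (2R,5E)-2-(1-hydroxy-2-methylpropan-2-yl)-7-[(TBDPS)oxy]-5-methylhept-5-enal | OCC(C)(C)[C@H](C=O)CC/C(C)=C/CO[Si](c1ccccc1)(c1ccccc1)C(C)(C)C | intermediate
15 | (3R)-3-{(3E)-5-[(TBDPS)oxy]-3-methylpent-3-en-1-yl}-4,4-dimethyloxolan-2-ol (anomer mixture) | OC1OCC(C)(C)[C@H]1CC/C(C)=C/CO[Si](c2ccccc2)(c2ccccc2)C(C)(C)C | intermediate
16 | vinylmagnesium bromide | C=C[Mg]Br | starting material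
17 | bromomagnesium (3R,6E)-3-formyl-8-[(TBDPS)oxy]-2,2,6-trimethyloct-6-en-1-olate (ring-opened magnesium alkoxide of 15) | Br[Mg]OCC(C)(C)[C@H](C=O)CC/C(C)=C/CO[Si](c1ccccc1)(c1ccccc1)C(C)(C)C | intermediate
18 | (3R,4RS)-3-{(3E)-5-[(TBDPS)oxy]-3-methylpent-3-en-1-yl}-2,2-dimethylhex-5-ene-1,4-diol | OCC(C)(C)[C@H](C(O)C=C)CC/C(C)=C/CO[Si](c1ccccc1)(c1ccccc1)C(C)(C)C | intermediate
19 | (3R)-3-{(3E)-5-[(TBDPS)oxy]-3-methylpent-3-en-1-yl}-2,2-dimethyl-4-oxohex-5-enal | O=CC(C)(C)[C@H](C(=O)C=C)CC/C(C)=C/CO[Si](c1ccccc1)(c1ccccc1)C(C)(C)C | intermediate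
20 | (2R,4R)-2-{(3E)-5-[(TBDPS)oxy]-3-methylpent-3-en-1-yl}-4-hydroxy-3,3-dimethylcyclohexan-1-one | O=C1CC[C@@H](O)C(C)(C)[C@H]1CC/C(C)=C/CO[Si](c2ccccc2)(c2ccccc2)C(C)(C)C | intermediate
21 | methyltriphenylphosphonium bromide | C[P+](c1ccccc1)(c1ccccc1)c1ccccc1.[Br-] | starting material
22 | (1R,3S)-3-{(3E)-5-[(TBDPS)oxy]-3-methylpent-3-en-1-yl}-2,2-dimethyl-4-methylidenecyclohexan-1-ol | C=C1CC[C@@H](O)C(C)(C)[C@H]1CC/C(C)=C/CO[Si](c2ccccc2)(c2ccccc2)C(C)(C)C | intermediate
23 | (1R,3S)-3-[(3E)-5-hydroxy-3-methylpent-3-en-1-yl]-2,2-dimethyl-4-methylidenecyclohexan-1-ol | C=C1CC[C@@H](O)C(C)(C)[C@H]1CC/C(C)=C/CO | intermediate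
24 | isofraxidin, 7-hydroxy-6,8-dimethoxy-2H-chromen-2-one | COc1cc2ccc(=O)oc2c(OC)c1O | starting material
25 | 7-{[(2E)-5-[(1S,3R)-3-hydroxy-2,2-dimethyl-6-methylidenecyclohexyl]-3-methylpent-2-en-1-yl]oxy}-6,8-dimethoxy-2H-chromen-2-one (CNP0306576.1) | C=C1CC[C@@H](O)C(C)(C)[C@H]1CC/C(C)=C/COc1c(OC)cc2ccc(=O)oc2c1OC | target

Total step count: 11. Longest linear sequence: 11 steps (1 → 25).

Steps most likely to fail

Step 8. Electron transfer to the vinyl ketone may outrun ring closure, giving hydrodimerization, plain conjugate reduction or reductive aldol closure to a five-membered ring, and facial selectivity at the new carbinol carbon may be low. The fallback sets out from keto aldehyde 19 and makes the same bond by carbene-catalysed polarity reversal of the aldehyde. An intramolecular Stetter reaction (2-mesityl-6,7-dihydro-5H-pyrrolo[2,1-c][1,2,4]triazol-2-ium chloride and KN(SiMe3)2, each 20 mol%, toluene, rt) should give (3R)-3-{(3E)-5-[(TBDPS)oxy]-3-methylpent-3-en-1-yl}-2,2-dimethylcyclohexane-1,4-dione F1. Takai–Lombardo methylenation (Zn, CH2Br2, TiCl4, THF–CH2Cl2, 0 °C) is non-basic and should react only at the ketone flanked by the tertiary carbon, not at the neopentyl ketone, giving (3S)-3-{(3E)-5-[(TBDPS)oxy]-3-methylpent-3-en-1-yl}-2,2-dimethyl-4-methylidenecyclohexan-1-one F2. NaBH4 (MeOH, −20 °C) should then add hydride axially to give the equatorial alcohol cis to the side chain, which is 22, where the route is rejoined.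

Step 4. The aliphatic nitroalkene may react slowly, isomerize to the β,γ-unsaturated nitro compound under the amine catalyst, or be attacked with insufficient facial selectivity. The fallback sets out from isobutyraldehyde 10 and nitroalkene 9 and replaces catalysis by a stoichiometric auxiliary. Condensation of 10 with (S)-1-amino-2-(methoxymethyl)pyrrolidine should give the hydrazone (S,E)-2-(methoxymethyl)-N-(2-methylpropylidene)pyrrolidin-1-amine F3. Deprotonation with LiN(iPr)2 (THF, −78 °C) and conjugate addition of the aza-enolate to 9 should give the SAMP hydrazone of (R)-aldehyde 11 F4 (the antipodal auxiliary is used if induction runs the other way). Hydrolysis with aqueous oxalic acid (Et2O, rt) returns to nitro aldehyde 11, which is reduced with NaBH4 as in step 4.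

Step 5. Reduction may stall at the oxime stage, or the α-branched aldehyde may be lost during hydrolysis. The fallback sets out from nitro alcohol 12 and passes through the carboxylic acid oxidation level. NaNO2, AcOH, DMSO, 35 °C should convert the primary nitro group into (2R,5E)-2-(1-hydroxy-2-methylpropan-2-yl)-7-[(TBDPS)oxy]-5-methylhept-5-enoic acid F5, which closes on mildly acidic work-up to (3R)-3-{(3E)-5-[(TBDPS)oxy]-3-methylpent-3-en-1-yl}-4,4-dimethyloxolan-2-one F6. Reduction with iBu2AlH (CH2Cl2, −78 °C) comes back to lactol 15.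

Further compounds
F1 | step 8 | (3R)-3-{(3E)-5-[(TBDPS)oxy]-3-methylpent-3-en-1-yl}-2,2-dimethylcyclohexane-1,4-dione | O=C1CCC(=O)C(C)(C)[C@H]1CC/C(C)=C/CO[Si](c2ccccc2)(c2ccccc2)C(C)(C)C
F2 | step 8 | (3S)-3-{(3E)-5-[(TBDPS)oxy]-3-methylpent-3-en-1-yl}-2,2-dimethyl-4-methylidenecyclohexan-1-one | C=C1CCC(=O)C(C)(C)[C@H]1CC/C(C)=C/CO[Si](c2ccccc2)(c2ccccc2)C(C)(C)C
F3 | step 4 | (S,E)-2-(methoxymethyl)-N-(2-methylpropylidene)pyrrolidin-1-amine | COC[C@@H]1CCCN1/N=C/C(C)C
F4 | step 4 | SAMP hydrazone of (R)-aldehyde 11 | COC[C@@H]1CCCN1/N=C/C(C)(C)[C@H](C[N+](=O)[O-])CC/C(C)=C/CO[Si](c1ccccc1)(c1ccccc1)C(C)(C)C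
F5 | step 5 | (2R,5E)-2-(1-hydroxy-2-methylpropan-2-yl)-7-[(TBDPS)oxy]-5-methylhept-5-enoic acid | OCC(C)(C)[C@H](C(O)=O)CC/C(C)=C/CO[Si](c1ccccc1)(c1ccccc1)C(C)(C)C
F6 | step 5 | (3R)-3-{(3E)-5-[(TBDPS)oxy]-3-methylpent-3-en-1-yl}-4,4-dimethyloxolan-2-one | O=C1OCC(C)(C)[C@H]1CC/C(C)=C/CO[Si](c2ccccc2)(c2ccccc2)C(C)(C)C
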